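A small charge of free enzyme, 0.40 µM, works through a far larger charge of starting material, 0.050 M, while the gas enters solution as second substrate. I want the fraction of the charge that becomes target by 4.0 min.

the same everywhere: starting material 0.050 M; gas 4.2 mM (held)
- east: free enzyme 0.27 µM; run made earlier
- west: free enzyme 0.60 µM; run made earlier
- flask: free enzyme 0.40 µM; time 4.0 min

| east: time / min | east: target / % | west: time / min | west: target / % |
|---|---|---|---|
| 1.00 | 0.7 | 0.333 | 0 |
| 2.00 | 0.7 | 0.667 | 0.9 |
| 3.00 | 2.1 | 1.50 | 2.0 |
| 4.00 | 3.4 | 4.00 | 5.0 |

(standard deviation of a reading: 0.5 percentage points)

- at the start none of the gas is in solution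
- second substrate is what gas becomes in solution

1. amount of target at 4.0 min, in percent of the starting material charged
2. concentration of second substrate in solution at 4.0 min, in percent of saturation

The last east reading, divided by its enzyme and time, gives 0.0315 µM⁻¹ min⁻¹, and the last west reading gives 0.0208 µM⁻¹ min⁻¹. The two runs therefore part visibly, but this flask's enzyme lies between theirs. So I pool them: the two fractions summed, over the two enzyme charges summed and the time, give 0.0241 µM⁻¹ min⁻¹, the enzyme-time constant, which is the fraction of the charge turned per unit of enzyme and per minute, as a reading with the scatter of the runs.

I treat the starting material as pseudo-first-order. In this flask the curve then leaves zero with slope 0.00964 min⁻¹ and heads for the level of the whole charge. That tangent meets that level at 104 min, and a single exponential rise joins the two ends. The flask's reading comes far before this knee, so the curve is still nearly straight and I commit to 3.79 % target. This reckoning has no term for second substrate, so I give no figure for it.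

The forecast, holding that “gas dissolution limits the rate”, gives 4.1 % target and 19 % of saturation, so its target stands 0.31 percentage points above mine.

The flask gives 3.87 % target and 94.0 % of saturation.

    starting material + free enzyme ⇌ first complex (K = 6.00 M⁻¹, k = 4.31 × 10⁵ M⁻¹ s⁻¹)
    first complex ⇌ loaded enzyme + first product (K = 0.0350 M, k = 131 s⁻¹)
    second substrate + loaded enzyme ⇌ second complex (K = 600 M⁻¹, k = 1.36 × 10⁶ M⁻¹ s⁻¹)
    second complex → free enzyme + target (k = 103 s⁻¹)
    gas ⇌ second substrate, rate k5*(csat - [second substrate]) (kL = 0.0324 s⁻¹)

The second substrate stands 75 points above the forecast. The flask's target stands 0.080 points above the 3.79 % I reckoned from the enzyme-time constant. For the same flask read at 15 min, 0.0241 µM⁻¹ min⁻¹ gives 13.4 %. That flask holds 14.0 % target, with 86 % of the starting material left unbound.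

The runs were generated by integration from invented constants; noise was put on by code.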